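**Retrosynthetic overview**

1. Numbering: ArCH2 = C7, CH = C8, the CH2OH on C8 = C9; primed atoms belong to the half with the tertiary alcohol (C8').
2. Feature: C7 and the oxygen on C9', and likewise C7' and the oxygen on C9, are the ends of five-atom chains (C7–C8–C8'–C9'–O and C7'–C8'–C8–C9–O). Bonding both pairs gives a cis-fused 3,7-dioxabicyclo[3.3.0]octane with the C8' hydroxyl at the ring fusion, so the target is the double benzylic hydrogenolysis product of that bicycle.
3. Ring B (O–C7'–C8'–C8–C9) is cut at C7'–C8': Norrish–Yang photocyclisation of a trans-5-aryl-4-(arylmethoxymethyl)oxolan-3-one (ring A, ketone at C8').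
4. Ring A (O–C7–C8–C8'–C9') comes from an Evans syn-aldol (C7–C8 bond, sets C7), one-carbon homologation to a chloromethyl ketone (C9') and O-alkylation; C8 is then equilibrated trans to the C7 aryl group.
5. Ring order: ring A (step 6), ring B (step 7), both opened in step 8. Chirality is relayed C7 → C8 → C8', and C7 is then erased.

Key step: step 7

Assumption: the photocyclisation is drawn with the C7' aryl group on the convex (exo) face; either C7' epimer leads to the same target because C7' becomes CH2 in the last step.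

**Step 1**
Reactants: 1 4-benzyloxy-3-methoxybenzyl alcohol; 2 methyl acrylate
Product: 4 3-[(4-benzyloxy-3-methoxyphenyl)methoxy]propanoic acid, via methyl ester 3 (not isolated)
Conditions: NaH (0.1 equiv), THF, 0 °C to rt; then LiOH, THF/MeOH/H2O, rt; 1 M HCl to pH 3, 0 °C
Reagents that add atoms: lithium hydroxide, [Li+].[OH-]
Why: Base-catalysed oxa-Michael addition of the benzylic alkoxide to the acrylate followed by saponification; the methyl ester is chosen because hydroxide cleaves it, whereas acidic cleavage of a tert-butyl ester would endanger the electron-rich 4-alkoxybenzyl-type ether, and any transesterified ester converges on the same acid.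

**Step 2**
Reactants: 4 3-[(4-benzyloxy-3-methoxyphenyl)methoxy]propanoic acid; 5 (R)-4-benzyl-1,3-oxazolidin-2-one
Product: 7 (R)-4-benzyl-3-{3-[(4-benzyloxy-3-methoxyphenyl)methoxy]propanoyl}-1,3-oxazolidin-2-one, via mixed pivalic anhydride 6 (not isolated)
Conditions: PivCl, Et3N, THF, −20 °C; then LiCl, 5, −20 °C to rt
Reagents that add atoms: none
Why: Standard N-acylation of an oxazolidinone through the mixed pivalic anhydride with LiCl/Et3N activation, the oxazolidinone attacking the less hindered carbonyl of 6.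

**Step 3**
Reactants: 7 (R)-4-benzyl-3-{3-[(4-benzyloxy-3-methoxyphenyl)methoxy]propanoyl}-1,3-oxazolidin-2-one; 8 4-benzyloxy-3-methoxybenzaldehyde
Product: 11 (R)-4-benzyl-3-[(2R,3R)-3-(4-benzyloxy-3-methoxyphenyl)-2-{[(4-benzyloxy-3-methoxyphenyl)methoxy]methyl}-3-hydroxypropanoyl]-1,3-oxazolidin-2-one, via (Z)-boron enolate 9 (not isolated), via boron aldolate 10 (not isolated)
Conditions: Bu2BOTf, iPr2NEt, CH2Cl2, −78 to 0 °C; 8, −78 to 0 °C; pH 7 buffer, MeOH, 30% H2O2, 0 °C
Reagents that add atoms: none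
Why: Evans syn-aldol reaction: soft enolisation gives the (Z)-boron enolate 9, which adds to the aldehyde through a closed chair transition state on the enolate face away from the benzyl group of the (R)-auxiliary, so the 2,3-syn adduct with the (3R) carbinol centre (the future C7) and the (2R) centre (C8, equilibrated later) is expected.

**Step 4**
Reactants: 11 (R)-4-benzyl-3-[(2R,3R)-3-(4-benzyloxy-3-methoxyphenyl)-2-{[(4-benzyloxy-3-methoxyphenyl)methoxy]methyl}-3-hydroxypropanoyl]-1,3-oxazolidin-2-one
Product: 12 (2R,3R)-3-(4-benzyloxy-3-methoxyphenyl)-2-{[(4-benzyloxy-3-methoxyphenyl)methoxy]methyl}-3-hydroxy-N-methoxy-N-methylpropanamide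
Conditions: MeNH(OMe)·HCl, AlMe3, CH2Cl2, −20 to 0 °C; aq. Rochelle salt
Reagents that add atoms: N,O-dimethylhydroxylamine hydrochloride, CNOC.Cl
Why: Aluminium amide transamidation of a β-hydroxy acyl oxazolidinone (Weinreb amide formation), assisted by the free hydroxyl through an aluminium chelate, cleaves the exocyclic acyl–N bond without epimerisation and returns the auxiliary.

**Step 5**
Reactants: 12 (2R,3R)-3-(4-benzyloxy-3-methoxyphenyl)-2-{[(4-benzyloxy-3-methoxyphenyl)methoxy]methyl}-3-hydroxy-N-methoxy-N-methylpropanamide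
Product: 14 (3R,4R)-4-(4-benzyloxy-3-methoxyphenyl)-3-{[(4-benzyloxy-3-methoxyphenyl)methoxy]methyl}-1-chloro-4-hydroxybutan-2-one, via dilithium tetrahedral adduct 13 (not isolated)
Conditions: MeLi·LiBr (1 equiv), THF, −78 °C; ICH2Cl (3 equiv), then MeLi·LiBr (2.5 equiv) dropwise, −78 °C; AcOH, −78 °C
Reagents that add atoms: chloroiodomethane, ClCI
Why: Chloromethyllithium, generated by iodine–lithium exchange in the presence of the pre-formed lithium alkoxide of 12, adds once to the Weinreb amide because the chelated adduct 13 survives until the acidic quench (Weinreb ketone synthesis with a lithium carbenoid), and no stereocentre is touched.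

**Step 6**
Reactants: 14 (3R,4R)-4-(4-benzyloxy-3-methoxyphenyl)-3-{[(4-benzyloxy-3-methoxyphenyl)methoxy]methyl}-1-chloro-4-hydroxybutan-2-one
Product: 16 (4S,5R)-5-(4-benzyloxy-3-methoxyphenyl)-4-{[(4-benzyloxy-3-methoxyphenyl)methoxy]methyl}oxolan-3-one (trans), via cis-ketone 15 (not isolated)
Conditions: K2CO3, MeCN, 0 °C to rt; then DBU (0.2 equiv), rt
Reagents that add atoms: none
Why: Intramolecular Williamson etherification (5-exo-tet displacement of the activated α-chloro ketone by the C7 hydroxyl, retention at C7) closes ring A to the cis-ketone 15, and DBU then epimerises the enolisable C8 to the thermodynamically preferred trans isomer, so C8 is set under thermodynamic control by C7; 16 has to be freed from residual 15 because C7 is erased later and the C8 epimer would end as the enantiomer of the target.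

**Step 7**
Reactants: 16 (4S,5R)-5-(4-benzyloxy-3-methoxyphenyl)-4-{[(4-benzyloxy-3-methoxyphenyl)methoxy]methyl}oxolan-3-one
Product: 18 (1R,2S,5S,6R)-2,6-bis(4-benzyloxy-3-methoxyphenyl)-3,7-dioxabicyclo[3.3.0]octan-1-ol, via 1,5-biradical 17 (not isolated)
Conditions: hν (medium-pressure Hg lamp, Pyrex filter, λ > 300 nm), degassed benzene (0.01 M), rt
Reagents that add atoms: none
Why: Excitation of the ring-A ketone (n→π*) above 300 nm, where the aryl ethers are transparent, lets the carbonyl oxygen abstract one of the two C7' hydrogens of the arylmethyl ether through a seven-membered transition state (1,6-hydrogen transfer) to give the ketyl/benzylic α-oxy 1,5-biradical 17. Radical–radical combination of C8' with C7' then closes ring B as a five-membered ring; this is the Norrish–Yang photocyclisation of β-alkoxy ketones to 3-hydroxyoxolanes, a known reaction type. The new C8' centre is fixed by the substrate: the C9–O–C7' tether hangs from C8 on one face of ring A and a bicyclo[3.3.0] frame can only close cis, so the hydroxyl ends up cis to H8. The C7' centre is expected to place its aryl group on the convex face, but its configuration is immaterial because step 8 turns C7' into CH2. The step needs site selectivity for the C7' hydrogens over α-cleavage and other hydrogen transfers; the only γ-hydrogen (on C7) lies within ring A and cannot reach the oxygen, and the C7'–H bond is weakened by both the ether oxygen and the electron-rich arene.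

**Step 8**
Reactants: 18 (1R,2S,5S,6R)-2,6-bis(4-benzyloxy-3-methoxyphenyl)-3,7-dioxabicyclo[3.3.0]octan-1-ol
Product: 20 (2R,3R)-2,3-bis[(4-hydroxy-3-methoxyphenyl)methyl]butane-1,2,4-triol, via bisphenol 19 (not isolated)
Conditions: H2 (3 atm), 10% Pd/C, EtOH, rt
Reagents that add atoms: none
Why: Catalytic hydrogenolysis first removes the two O-benzyl groups to give bisphenol 19, whose ring C–O bonds at C7 and C7' are then p-hydroxybenzylic and should be cleaved on palladium under neutral conditions, each oxygen staying on C9' or C9 as a primary alcohol; C8 and C8' carry no benzylic C–O bond and keep their configuration, and the neutral medium avoids acid-induced Friedel–Crafts closure to an aryltetralin.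

**Compound list**

1 | 4-benzyloxy-3-methoxybenzyl alcohol | COc1cc(CO)ccc1OCc1ccccc1 | starting material
2 | methyl acrylate | C=CC(=O)OC | starting material
3 | methyl 3-[(4-benzyloxy-3-methoxyphenyl)methoxy]propanoate | COC(=O)CCOCc1ccc(OCc2ccccc2)c(OC)c1 | intermediate
4 | 3-[(4-benzyloxy-3-methoxyphenyl)methoxy]propanoic acid | OC(=O)CCOCc1ccc(OCc2ccccc2)c(OC)c1 | intermediate
5 | (R)-4-benzyl-1,3-oxazolidin-2-one | O=C1N[C@H](Cc2ccccc2)CO1 | starting material
6 | 3-[(4-benzyloxy-3-methoxyphenyl)methoxy]propanoic pivalic anhydride | CC(C)(C)C(=O)OC(=O)CCOCc1ccc(OCc2ccccc2)c(OC)c1 | intermediate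
7 | (R)-4-benzyl-3-{3-[(4-benzyloxy-3-methoxyphenyl)methoxy]propanoyl}-1,3-oxazolidin-2-one | O=C(CCOCc1ccc(OCc2ccccc2)c(OC)c1)N1[C@H](Cc2ccccc2)COC1=O | intermediate
8 | 4-benzyloxy-3-methoxybenzaldehyde | COc1cc(C=O)ccc1OCc1ccccc1 | starting material
9 | (Z)-dibutylboron enolate of 7 | CCCCB(CCCC)O/C(=C\COCc1ccc(OCc2ccccc2)c(OC)c1)N1[C@H](Cc2ccccc2)COC1=O | intermediate
10 | O-dibutylboryl aldolate of 11 | COc1cc([C@H](OB(CCCC)CCCC)[C@@H](COCc2ccc(OCc3ccccc3)c(OC)c2)C(=O)N2[C@H](Cc3ccccc3)COC2=O)ccc1OCc1ccccc1 | intermediate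
11 | (R)-4-benzyl-3-[(2R,3R)-3-(4-benzyloxy-3-methoxyphenyl)-2-{[(4-benzyloxy-3-methoxyphenyl)methoxy]methyl}-3-hydroxypropanoyl]-1,3-oxazolidin-2-one | COc1cc([C@H](O)[C@@H](COCc2ccc(OCc3ccccc3)c(OC)c2)C(=O)N2[C@H](Cc3ccccc3)COC2=O)ccc1OCc1ccccc1 | intermediate
12 | (2R,3R)-3-(4-benzyloxy-3-methoxyphenyl)-2-{[(4-benzyloxy-3-methoxyphenyl)methoxy]methyl}-3-hydroxy-N-methoxy-N-methylpropanamide | COc1cc([C@H](O)[C@@H](COCc2ccc(OCc3ccccc3)c(OC)c2)C(=O)N(C)OC)ccc1OCc1ccccc1 | intermediate
13 | dilithium tetrahedral adduct of 12 with chloromethyllithium (new carbinol centre undefined) | COc1cc([C@H](O[Li])[C@@H](COCc2ccc(OCc3ccccc3)c(OC)c2)C(O[Li])(CCl)N(C)OC)ccc1OCc1ccccc1 | intermediate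
14 | (3R,4R)-4-(4-benzyloxy-3-methoxyphenyl)-3-{[(4-benzyloxy-3-methoxyphenyl)methoxy]methyl}-1-chloro-4-hydroxybutan-2-one | COc1cc([C@H](O)[C@@H](COCc2ccc(OCc3ccccc3)c(OC)c2)C(=O)CCl)ccc1OCc1ccccc1 | intermediate
15 | (4R,5R)-5-(4-benzyloxy-3-methoxyphenyl)-4-{[(4-benzyloxy-3-methoxyphenyl)methoxy]methyl}oxolan-3-one (cis) | COc1cc([C@H]2[C@@H](COCc3ccc(OCc4ccccc4)c(OC)c3)C(=O)CO2)ccc1OCc1ccccc1 | intermediate
16 | (4S,5R)-5-(4-benzyloxy-3-methoxyphenyl)-4-{[(4-benzyloxy-3-methoxyphenyl)methoxy]methyl}oxolan-3-one (trans) | COc1cc([C@H]2[C@H](COCc3ccc(OCc4ccccc4)c(OC)c3)C(=O)CO2)ccc1OCc1ccccc1 | intermediate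
17 | 1,5-biradical from 16 (ketyl radical at C8', benzylic α-oxy radical at C7') | COc1cc([C@H]2[C@H](CO[CH]c3ccc(OCc4ccccc4)c(OC)c3)[C](O)CO2)ccc1OCc1ccccc1 | intermediate
18 | (1R,2S,5S,6R)-2,6-bis(4-benzyloxy-3-methoxyphenyl)-3,7-dioxabicyclo[3.3.0]octan-1-ol (cis-fused, aryl groups exo) | COc1cc([C@H]2[C@@H]3CO[C@@H](c4ccc(OCc5ccccc5)c(OC)c4)[C@]3(O)CO2)ccc1OCc1ccccc1 | intermediate
19 | (1R,2S,5S,6R)-2,6-bis(4-hydroxy-3-methoxyphenyl)-3,7-dioxabicyclo[3.3.0]octan-1-ol | COc1cc([C@H]2[C@@H]3CO[C@@H](c4ccc(O)c(OC)c4)[C@]3(O)CO2)ccc1O | intermediate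
20 | (2R,3R)-2,3-bis[(4-hydroxy-3-methoxyphenyl)methyl]butane-1,2,4-triol | COc1cc(C[C@H](CO)[C@@](O)(CO)Cc2ccc(O)c(OC)c2)ccc1O | target

**Step count and risks**

Total step count: 8. Longest linear sequence: 8 steps (1 to 20).

Steps most likely to fail:

1. Step 7 (key step). The excited oxolanone may undergo α-cleavage with decarbonylation, or be deactivated by charge transfer to the electron-rich aryl group on C7, so that hydrogen transfer from C7' is slow and the substrate is consumed unproductively. Fallback, setting out from 16 and returning at 20: Wittig olefination of the ketone with the ylide from (4-benzyloxy-3-methoxybenzyl)triphenylphosphonium chloride F1 (made from commercial 4-benzyloxy-3-methoxybenzyl chloride and PPh3; NaHMDS, THF) would give the 3-arylmethylidene oxolane F2 (alkene geometry immaterial). Dihydroxylation with OsO4 (cat.)/NMO should occur on the face of ring A opposite to the C8 side chain and give the diol F3, with the tertiary C8' hydroxyl cis to H8 as in 18 and an extra benzylic hydroxyl on C7'. Hydrogenolysis of F3 under the conditions of step 8 then removes the benzylic C7'–OH, the ring C7–O bond, the arylmethyl ether on the C9 oxygen and the benzyl ethers, and arrives at 20.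

2. Step 8. Hydrogenolysis may stop after O-debenzylation or after opening only one ring, because the C7'–O bond is flanked by the fully substituted C8'; adding acid to force it would invite Friedel–Crafts closure to an aryltetralin. Fallback, setting out from 18 and returning at 20: ionic hydrogenation of 18 with excess Et3SiH and BF3·OEt2 in CH2Cl2 at −78 °C, while both phenols are still benzylated, would open both p-alkoxybenzylic C–O bonds by hydride capture of the benzylic cations and give the dibenzyl ether of the target F4. The two O-benzyl groups are then removed with H2, Pd/C in EtOH/EtOAc to give 20.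

3. Step 5. The carbenoid may decompose before it adds, or the lithium aldolate of 12 may fragment by retro-aldol cleavage under the strongly basic conditions. Fallback, setting out from 12 and returning at 15 (which is equilibrated to 16 with DBU as in step 6): MeMgBr (excess, THF, 0 °C) converts the Weinreb amide into the β-hydroxy methyl ketone F5. Detrifluoroacetylative diazo transfer (LiHMDS, CF3CO2CH2CF3, THF, −78 °C, giving the trifluoroacetylated diketone F6; then MsN3, Et3N, aqueous MeCN) gives the α-diazo ketone F7. Rh2(OAc)4 (cat.) in CH2Cl2 at rt then effects intramolecular carbenoid O–H insertion of the C7 hydroxyl and closes ring A under neutral conditions to 15.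

**Further compounds**

F1 | step 7 | (4-benzyloxy-3-methoxybenzyl)triphenylphosphonium chloride | COc1cc(C[P+](c2ccccc2)(c2ccccc2)c2ccccc2)ccc1OCc1ccccc1.[Cl-]
F2 | step 7 | (2R,3S)-2-(4-benzyloxy-3-methoxyphenyl)-3-{[(4-benzyloxy-3-methoxyphenyl)methoxy]methyl}-4-[(4-benzyloxy-3-methoxyphenyl)methylidene]oxolane | COc1cc([C@H]2[C@H](COCc3ccc(OCc4ccccc4)c(OC)c3)C(=Cc3ccc(OCc4ccccc4)c(OC)c3)CO2)ccc1OCc1ccccc1
F3 | step 7 | (3R,4S,5R)-5-(4-benzyloxy-3-methoxyphenyl)-4-{[(4-benzyloxy-3-methoxyphenyl)methoxy]methyl}-3-[(4-benzyloxy-3-methoxyphenyl)(hydroxy)methyl]oxolan-3-ol (C7' carbinol centre undefined) | COc1cc([C@H]2[C@H](COCc3ccc(OCc4ccccc4)c(OC)c3)[C@](O)(C(O)c3ccc(OCc4ccccc4)c(OC)c3)CO2)ccc1OCc1ccccc1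
F4 | step 8 | (2R,3R)-2,3-bis[(4-benzyloxy-3-methoxyphenyl)methyl]butane-1,2,4-triol | COc1cc(C[C@H](CO)[C@@](O)(CO)Cc2ccc(OCc3ccccc3)c(OC)c2)ccc1OCc1ccccc1
F5 | step 5 | (3R,4R)-4-(4-benzyloxy-3-methoxyphenyl)-3-{[(4-benzyloxy-3-methoxyphenyl)methoxy]methyl}-4-hydroxybutan-2-one | COc1cc([C@H](O)[C@@H](COCc2ccc(OCc3ccccc3)c(OC)c2)C(C)=O)ccc1OCc1ccccc1
F6 | step 5 | (5R,6R)-6-(4-benzyloxy-3-methoxyphenyl)-5-{[(4-benzyloxy-3-methoxyphenyl)methoxy]methyl}-1,1,1-trifluoro-6-hydroxyhexane-2,4-dione | COc1cc([C@H](O)[C@@H](COCc2ccc(OCc3ccccc3)c(OC)c2)C(=O)CC(=O)C(F)(F)F)ccc1OCc1ccccc1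
F7 | step 5 | (3R,4R)-4-(4-benzyloxy-3-methoxyphenyl)-3-{[(4-benzyloxy-3-methoxyphenyl)methoxy]methyl}-1-diazo-4-hydroxybutan-2-one | COc1cc([C@H](O)[C@@H](COCc2ccc(OCc3ccccc3)c(OC)c2)C(=O)C=[N+]=[N-])ccc1OCc1ccccc1
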